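## Retrosynthetic overview

1. Target 7 ⇒ 18-hydroxy acid 5 by O-acetylation (last step).
2. Key disconnection, C18–O: 5 ⇒ (13S)-labd-8(17)-en-15-oic acid 4 by late-stage hydroxylation of the equatorial C4 methyl, which also creates the C4 stereocentre.
3. 4 ⇒ aldehyde 3 ⇒ enal 2: C13 is set by a stereoconvergent conjugate reduction of the 13E/13Z enal, then the aldehyde is oxidised.
4. 2 ⇒ (+)-manool 1 by oxidative 1,3-transposition of its tertiary allylic alcohol.
5. No ring is formed: rings A and B (C5, C9, C10) and the 8(17)-methylene are carried intact from 1.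

Assumption: (+)-manool, a perfumery labdane diterpenol, is taken as an inexpensive commercial starting material. The target is read as (4R,5R,9S,10R,13S)-18-acetoxylabd-8(17)-en-15-oic acid, with the acetoxymethyl group equatorial (α) and the methyl group axial (β) on C4.

## Route

Step 1
Reactants: 1 (+)-manool, (5S,9S,10S,13R)-labda-8(17),14-dien-13-ol
Product: 2 (5S,9S,10S)-labda-8(17),13-dien-15-al as 13E/13Z mixture (about 2:1)
Conditions: pyridinium chlorochromate [C5H5NH][CrO3Cl] (2.5 equiv), 4 Å MS, CH2Cl2, 23 °C, 4 h
Reagents that add atoms: pyridinium chlorochromate, [O-][Cr](=O)(=O)Cl.c1cc[nH+]cc1 (one oxo oxygen becomes the C15 carbonyl oxygen; the C13 oxygen of 1 leaves on chromium)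
Why: Babler–Dauben oxidative 1,3-transposition, in which the hexavalent chromium oxo reagent moves the oxygen function from C13 to C15 by a [3,3]-shift and oxidises it there to the conjugated enal, while the hindered 8(17)-methylene is untouched at room temperature; the C13 stereocentre of manool is erased on purpose and the E/Z ratio does not matter because step 2 is stereoconvergent.

Step 2
Reactants: 2 (5S,9S,10S)-labda-8(17),13-dien-15-al as 13E/13Z mixture
Product: 3 (5S,9S,10S,13S)-labd-8(17)-en-15-al
Conditions: morpholinium salt of (S)-TRIP [(S)-3,3′-bis(2,4,6-triisopropylphenyl)-1,1′-binaphthyl-2,2′-diyl hydrogen phosphate] (20 mol %), Hantzsch ester (diethyl 2,6-dimethyl-1,4-dihydropyridine-3,5-dicarboxylate, 1.2 equiv), 1,4-dioxane, 50 °C, 24 h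
Reagents that add atoms: none
Why: Iminium-ion organocatalytic transfer hydrogenation with a chiral phosphate counteranion (asymmetric counteranion-directed catalysis), in which the amine condenses reversibly with both enal isomers and these interconvert faster than hydride is delivered, so the mixture converges on one C13 epimer fixed by the chiral anion and not by the remote decalin; 13S corresponds to the (S)-citronellal series, so the catalyst is the mirror image of the one that takes citral to (R)-citronellal, and the isolated 1,1-disubstituted alkene is inert to the dihydropyridine.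

Step 3
Reactants: 3 (5S,9S,10S,13S)-labd-8(17)-en-15-al
Product: 4 (5S,9S,10S,13S)-labd-8(17)-en-15-oic acid
Conditions: NaClO2 (3 equiv), NaH2PO4 (3 equiv), 2-methyl-2-butene (10 equiv), t-BuOH/H2O (4:1), 0 °C → rt
Reagents that add atoms: sodium chlorite, [Na+].[O-]Cl=O
Why: Pinnick oxidation converts the aldehyde to the acid under buffered conditions without risk to C13 (it is not α to the carbonyl), and the excess 2-methyl-2-butene traps hypochlorous acid before it can chlorinate the exocyclic alkene.

Step 4
Reactants: 4 (5S,9S,10S,13S)-labd-8(17)-en-15-oic acid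
Product: 5 (4R,5R,9S,10R,13S)-18-hydroxylabd-8(17)-en-15-oic acid
Conditions: tunnel-widened variant of the CYP153A (Marinobacter aquaeolei) haem domain fused to the P450 BM3 reductase (clarified E. coli lysate, about 0.5 mol % haem iron enzyme), NADP+ (cat.), D-glucose (2 equiv), glucose dehydrogenase, air, KPi buffer pH 7.5, 2-hydroxypropyl-β-cyclodextrin, 25 °C
Reagents that add atoms: dioxygen, O=O
Why: Proposed new method: carboxylate-anchored cytochrome P450 ω-hydroxylation of a terpenoid acid at its equatorial C4 methyl – the fatty-acid ω-hydroxylase binds the C15 carboxylate at the mouth of its substrate tunnel and threads the lipophilic rest towards the haem, and because the trans-decalin locks C11–C9–C10–C5–C4–C18 in an all-anti zigzag, acid 4 behaves as a rigid branched decanoic acid whose true chain terminus is the equatorial 4α-methyl (C18), the only C–H bond able to reach the ferryl (tetravalent iron–oxo) porphyrin radical cation at the narrow end of the tunnel, whereas the axial C19 methyl is lateral and screened by the syn-axial C20, the C2 and C3 methylenes lie off the chain axis, and C16 and the 8(17)-alkene sit far back near the anchor; hydrogen-atom abstraction from C18 followed by oxygen rebound forms the C–O bond, the enzyme's choice between the two diastereotopic methyls makes C4 a stereocentre of R configuration (CH2OH α-equatorial, CH3 β-axial), and no existing stereocentre is touched; the closest known reaction types are the P450 ω-hydroxylation of medium-chain fatty acids by CYP153A–reductase fusions and the microbial P450 hydroxylation of the C18 methyl of labdane diterpenols.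

Step 5
Reactants: 5 (4R,5R,9S,10R,13S)-18-hydroxylabd-8(17)-en-15-oic acid
Product: 7 (4R,5R,9S,10R,13S)-18-acetoxylabd-8(17)-en-15-oic acid (target), via C15 acetic mixed anhydride 6 (not isolated)
Conditions: Ac2O (4 equiv), pyridine, DMAP (5 mol %), CH2Cl2, 0 °C → rt; then H2O/THF, NaHCO3, rt, 1 h; aq. KHSO4 to pH 3
Reagents that add atoms: acetic anhydride, CC(=O)OC(C)=O
Why: Standard pyridine/DMAP acetylation, in which the neopentyl-type C18 primary alcohol is acetylated and the C15 acid is converted for the time being into mixed anhydride 6, which the aqueous bicarbonate work-up hydrolyses at its acetyl carbonyl while the C18 acetate survives; no stereocentre is affected.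

## Compound list

1 | (+)-manool, (5S,9S,10S,13R)-labda-8(17),14-dien-13-ol | C=C1CC[C@H]2C(C)(C)CCC[C@]2(C)[C@H]1CC[C@@](C)(O)C=C | starting material
2 | (5S,9S,10S)-labda-8(17),13-dien-15-al, 13E/13Z mixture, E major (C13=C14 geometry left open in the SMILES because both isomers are present) | C=C1CC[C@H]2C(C)(C)CCC[C@]2(C)[C@H]1CCC(C)=CC=O | intermediate
3 | (5S,9S,10S,13S)-labd-8(17)-en-15-al | C=C1CC[C@H]2C(C)(C)CCC[C@]2(C)[C@H]1CC[C@H](C)CC=O | intermediate
4 | (5S,9S,10S,13S)-labd-8(17)-en-15-oic acid | C=C1CC[C@H]2C(C)(C)CCC[C@]2(C)[C@H]1CC[C@H](C)CC(=O)O | intermediate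
5 | (4R,5R,9S,10R,13S)-18-hydroxylabd-8(17)-en-15-oic acid (CH2OH equatorial/α on C4) | C=C1CC[C@H]2[C@](C)(CO)CCC[C@]2(C)[C@H]1CC[C@H](C)CC(=O)O | intermediate
6 | acetic (4R,5R,9S,10R,13S)-18-acetoxylabd-8(17)-en-15-oic anhydride | C=C1CC[C@H]2[C@](C)(COC(C)=O)CCC[C@]2(C)[C@H]1CC[C@H](C)CC(=O)OC(C)=O | intermediate (not isolated)
7 | (4R,5R,9S,10R,13S)-18-acetoxylabd-8(17)-en-15-oic acid, CNP0346003.1 | C=C1CC[C@H]2[C@](C)(COC(C)=O)CCC[C@]2(C)[C@H]1CC[C@H](C)CC(=O)O | target

## Step count and risks

Total steps: 5. Longest linear sequence: 5 steps (1 → 7).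

The three steps most likely to fail:

Step 4 (the proposed hydroxylation). The decalin may not thread the enzyme tunnel, or oxidation may drift to C2/C3, to the alkene, or onward to the C18 aldehyde. The fallback uses known chemistry, sets out from 1 and comes back at 7: the C–O bond is made first by a documented type of whole-cell biotransformation and carried through the sequence. Wild-type fungal cultures (Mucor plumbeus or Cunninghamella strains) are known to hydroxylate ring A of labdane diterpenols such as sclareol at C3β and at the equatorial C18 methyl. Incubation of manool 1 and chromatographic removal of the regioisomeric alcohols gives 18-hydroxymanool F1. Ac2O/pyridine at 0 °C acetylates only the primary alcohol and gives 18-acetoxymanool F2; the tertiary allylic alcohol does not react. Pyridinium chlorochromate in CH2Cl2 then gives 18-acetoxylabda-8(17),13-dien-15-al F3 as a 13E/13Z mixture. Morpholinium (S)-TRIP phosphate with Hantzsch ester gives (13S)-18-acetoxylabd-8(17)-en-15-al F4, and Pinnick oxidation (NaClO2, NaH2PO4, 2-methyl-2-butene) gives target 7 directly. The cost is a low-yielding, unselective first step on a cheap diterpenol in place of a selective last step.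

Step 2. Incomplete E/Z convergence or imperfect catalyst control would leave the C13 epimer, which is hard to remove; crystallisation of acid 4 is the only simple upgrade. The fallback sets out from 2 and comes back at 3: hydroxyl-directed asymmetric hydrogenation replaces organocatalysis. Luche reduction (NaBH4, CeCl3·7H2O, MeOH, 0 °C) and chromatography on AgNO3-impregnated silica give (13E)-labda-8(17),13-dien-15-ol F5 and (13Z)-labda-8(17),13-dien-15-ol F6. F5 is hydrogenated with Ru(OAc)2[(R)-BINAP] and F6 with Ru(OAc)2[(S)-BINAP] (H2 30–100 bar, MeOH). As with geraniol and nerol, both give the same S-configured product, (13S)-labd-8(17)-en-15-ol F7, and the isolated exocyclic alkene is not reduced. Dess–Martin periodinane in CH2Cl2 then gives aldehyde 3.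

Step 1. The acidic chromium reagent can dehydrate 1 or trigger cyclisation of the allylic cation onto the 8(17)-alkene to pimarane-type tricycles, so the yield may be modest. The fallback sets out from 1 and comes back at 2: the transposition is separated from the oxidation. Redox-neutral 1,3-transposition with Ph3SiOReO3 (2 mol %, Et2O, −50 → 0 °C) equilibrates 1 with the primary allylic alcohol labda-8(17),13-dien-15-ol F8 (13E/13Z mixture); unchanged 1 is recovered and recycled. MnO2 in CH2Cl2 then oxidises F8 to enal 2 under neutral conditions.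

## Further compounds

F1 | step 4 | 18-hydroxymanool, (4R,5R,9S,10R,13R)-labda-8(17),14-diene-13,18-diol | C=C1CC[C@H]2[C@](C)(CO)CCC[C@]2(C)[C@H]1CC[C@@](C)(O)C=C
F2 | step 4 | 18-acetoxymanool, (4R,5R,9S,10R,13R)-18-acetoxylabda-8(17),14-dien-13-ol | C=C1CC[C@H]2[C@](C)(COC(C)=O)CCC[C@]2(C)[C@H]1CC[C@@](C)(O)C=C
F3 | step 4 | (4R,5R,9S,10R)-18-acetoxylabda-8(17),13-dien-15-al, 13E/13Z mixture | C=C1CC[C@H]2[C@](C)(COC(C)=O)CCC[C@]2(C)[C@H]1CCC(C)=CC=O
F4 | step 4 | (4R,5R,9S,10R,13S)-18-acetoxylabd-8(17)-en-15-al | C=C1CC[C@H]2[C@](C)(COC(C)=O)CCC[C@]2(C)[C@H]1CC[C@H](C)CC=O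
F5 | step 2 | (5S,9S,10S,13E)-labda-8(17),13-dien-15-ol | C=C1CC[C@H]2C(C)(C)CCC[C@]2(C)[C@H]1CC/C(C)=C/CO
F6 | step 2 | (5S,9S,10S,13Z)-labda-8(17),13-dien-15-ol | C=C1CC[C@H]2C(C)(C)CCC[C@]2(C)[C@H]1CC/C(C)=C\CO
F7 | step 2 | (5S,9S,10S,13S)-labd-8(17)-en-15-ol | C=C1CC[C@H]2C(C)(C)CCC[C@]2(C)[C@H]1CC[C@H](C)CCO
F8 | step 1 | (5S,9S,10S)-labda-8(17),13-dien-15-ol, 13E/13Z mixture | C=C1CC[C@H]2C(C)(C)CCC[C@]2(C)[C@H]1CCC(C)=CCO
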